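**Strategy**

1. Cuts: first the dioxane C7–O bond (to the ring oxygen para to the propenoic acid chain), then, with C7 returned to a ketone and C9 to an ester, the C8–O aryl ether bond. The halves go back to acetovanillone + diethyl carbonate and to 3,4-dihydroxybenzaldehyde + a Wittig ylide.
2. Forward: both arenes are bought. The C8–O bond joins the halves, the ketone is reduced, the C9 ester is reduced, and the 1,4-dioxane ring, the only ring made, closes last through C7–O in acid.
3. Enabling feature: C8 of the dioxane ring sits between benzylic C7 and C9. With C7 as ketone and C9 as ester it is an enolisable 1,3-dicarbonyl alpha-carbon, and C7 is a para-oxybenzylic carbon whose C–O bond ionises reversibly in acid.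
4. Stereochemistry: C8 comes from a catalyst-controlled transfer hydrogenation run as a dynamic kinetic resolution. C7 comes from thermodynamic (trans) control in the reversible acid closure. The E-alkene comes from the stabilised ylide.

Key step: step 7

Remark on the chemistry: lignan numbering is used (C7 = benzylic carbon bearing the guaiacyl ring, C8 = the neighbouring carbon bearing the aryl ether oxygen, C9 = the CH2OH carbon). In the last step the acid-induced events are written in the order acetal and ester cleavage first, ring closure second; the outcome does not depend on this order.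

**Route**

Step 1
Reactants: 1 acetovanillone, 1-(4-hydroxy-3-methoxyphenyl)ethan-1-one
Product: 2 1-[3-methoxy-4-(methoxymethoxy)phenyl]ethan-1-one
Conditions: MOMCl, iPr2NEt, CH2Cl2, 0 °C to rt
Reagents that add atoms: chloromethyl methyl ether (MOMCl), COCCl
Why: Williamson-type O-alkylation of the phenol with the reactive alpha-chloro ether gives a methoxymethyl acetal that is inert to NaH, NBS, K2CO3, formate and borohydride and is shed in the final acid step.

Step 2
Reactants: 2 1-[3-methoxy-4-(methoxymethoxy)phenyl]ethan-1-one; 3 diethyl carbonate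
Product: 4 ethyl 3-[3-methoxy-4-(methoxymethoxy)phenyl]-3-oxopropanoate
Conditions: NaH (2.2 equiv), (EtO)2CO (3 equiv), THF, reflux; then AcOH, 0 °C
Reagents that add atoms: none
Why: Crossed Claisen condensation of the methyl ketone enolate with the non-enolisable carbonate, pulled forward by irreversible deprotonation of the beta-keto ester formed, installs C9 at the ester level.

Step 3
Reactants: 4 ethyl 3-[3-methoxy-4-(methoxymethoxy)phenyl]-3-oxopropanoate
Product: 5 ethyl 2-bromo-3-[3-methoxy-4-(methoxymethoxy)phenyl]-3-oxopropanoate (racemic)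
Conditions: NBS (1.0 equiv), Mg(ClO4)2 (10 mol %), EtOAc, 0 °C to rt
Reagents that add atoms: N-bromosuccinimide, O=C1CCC(=O)N1Br
Why: Lewis-acid-assisted electrophilic alpha-bromination of the 1,3-dicarbonyl enol stops at the monobromide and liberates no HBr, so the acetal and the acyl-deactivated arene are left alone.

Step 4
Reactants: 6 3,4-dihydroxybenzaldehyde
Product: 7 3-hydroxy-4-(methoxymethoxy)benzaldehyde
Conditions: MOMCl (1.0 equiv), K2CO3 (1.1 equiv), acetone, 0 °C to rt
Reagents that add atoms: chloromethyl methyl ether (MOMCl), COCCl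
Why: Regioselective Williamson-type mono-alkylation, in which only the more acidic 4-OH (para to the formyl group) is ionised by one equivalent of weak base and capped, so that the free 3-oxygen is reserved for C8 and the masked 4-oxygen for C7.

Step 5
Reactants: 7 3-hydroxy-4-(methoxymethoxy)benzaldehyde; 8 tert-butyl (triphenylphosphoranylidene)acetate
Product: 9 tert-butyl (E)-3-[3-hydroxy-4-(methoxymethoxy)phenyl]prop-2-enoate
Conditions: toluene, 60 °C
Reagents that add atoms: none
Why: Wittig olefination with an ester-stabilised ylide is E-selective and tolerates the free meta-phenol, which is too weakly acidic to quench the ylide.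

Step 6
Reactants: 5 ethyl 2-bromo-3-[3-methoxy-4-(methoxymethoxy)phenyl]-3-oxopropanoate (racemic); 9 tert-butyl (E)-3-[3-hydroxy-4-(methoxymethoxy)phenyl]prop-2-enoate
Product: 10 ethyl 2-{5-[(E)-3-tert-butoxy-3-oxoprop-1-en-1-yl]-2-(methoxymethoxy)phenoxy}-3-[3-methoxy-4-(methoxymethoxy)phenyl]-3-oxopropanoate (racemic, C8 configurationally labile)
Conditions: K2CO3, acetone, rt
Reagents that add atoms: none
Why: Williamson ether synthesis, the phenoxide of 9 displacing bromide by SN2 at the doubly carbonyl-activated carbon to form the C8–O bond; the new centre is racemic and is meant to stay labile.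

Step 7
Reactants: 10 ethyl 2-{5-[(E)-3-tert-butoxy-3-oxoprop-1-en-1-yl]-2-(methoxymethoxy)phenoxy}-3-[3-methoxy-4-(methoxymethoxy)phenyl]-3-oxopropanoate (racemic)
Product: 11 ethyl (2S,3R)-2-{5-[(E)-3-tert-butoxy-3-oxoprop-1-en-1-yl]-2-(methoxymethoxy)phenoxy}-3-hydroxy-3-[3-methoxy-4-(methoxymethoxy)phenyl]propanoate (syn)
Conditions: RuCl(p-cymene)[(S,S)-TsDPEN] (2 mol %), HCO2H/Et3N (5:2), CH2Cl2, 30 °C; minor diastereomer removed by chromatography or crystallisation
Reagents that add atoms: none
Why: Formate converts the catalyst into its Ru–H/N–H form, which passes hydride and proton to the aryl ketone through an outer-sphere six-membered transition state (Noyori asymmetric transfer hydrogenation run as a dynamic kinetic resolution), while Et3N keeps the two enantiomers of 10 in fast exchange through the C8 enol. The closest known reaction type is the Ru–TsDPEN transfer-hydrogenation DKR of alpha-alkoxy beta-keto esters with aryl ketones, which gives syn alpha-alkoxy beta-hydroxy esters; the alpha-aryloxy compound belongs to the same substrate class. No ring closes here; only the C7–H bond forms. C7 (3R) is controlled by the catalyst, the aryl ketone lying against the eta6-cymene ligand so that the (S,S)-complex should deliver hydride to one carbonyl face, and C8 (2S) is controlled by relative rate, the enantiomer leading to the syn alcohol being reduced faster and constantly replenished. The selectivity that matters is at C8, since C7 is erased later; it is secured by C8 being the alpha-carbon of a 1,3-dicarbonyl that also carries the aryloxy group (fast enolisation) and by the 4-oxyaryl ketone that the catalyst recognises. The outer-sphere mechanism should leave the cinnamate C=C, both esters and the acetals untouched.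

Step 8
Reactants: 11 ethyl (2S,3R)-2-{5-[(E)-3-tert-butoxy-3-oxoprop-1-en-1-yl]-2-(methoxymethoxy)phenoxy}-3-hydroxy-3-[3-methoxy-4-(methoxymethoxy)phenyl]propanoate
Product: 12 tert-butyl (E)-3-[3-({(1R,2R)-1,3-dihydroxy-1-[3-methoxy-4-(methoxymethoxy)phenyl]propan-2-yl}oxy)-4-(methoxymethoxy)phenyl]prop-2-enoate
Conditions: NaBH4, THF/EtOH, 0 °C to rt; aq NH4Cl
Reagents that add atoms: none
Why: Chemoselective borohydride ester reduction, the ethyl ester being activated by its alpha-aryloxy and beta-hydroxy groups while the hindered conjugated tert-butyl ester is inert to NaBH4; C8 is untouched and becomes R only because CH2OH now ranks below C7.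

Step 9
Reactants: 12 tert-butyl (E)-3-[3-({(1R,2R)-1,3-dihydroxy-1-[3-methoxy-4-(methoxymethoxy)phenyl]propan-2-yl}oxy)-4-(methoxymethoxy)phenyl]prop-2-enoate
Product: 15 (E)-3-[(2R,3R)-2-(4-hydroxy-3-methoxyphenyl)-3-(hydroxymethyl)-2,3-dihydro-1,4-benzodioxin-6-yl]prop-2-enoic acid (the target), via open-chain trihydroxy acid 13 (not isolated), via cis-benzodioxane acid 14 (not isolated)
Conditions: TFA/CH2Cl2/H2O (10:10:1), 0.01 M, 0 °C to rt, held until the trans/cis ratio no longer changes; then evaporation, MeOH/H2O, rt
Reagents that add atoms: none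
Why: Acid-mediated acetal hydrolysis and tert-butyl ester acidolysis are followed by SN1 etherification through the para-hydroxybenzylic cation (protonated para-quinone methide), the freed catechol 4-OH closing the dioxane ring at C7 in a 6-exo sense; because the C7–O bond re-ionises, the cis isomer 14 should drain into the trans isomer with aryl and CH2OH both pseudo-equatorial, so C7 is set R under thermodynamic control while C8 is not involved.

**Compound list**

1 | acetovanillone, 1-(4-hydroxy-3-methoxyphenyl)ethan-1-one | CC(=O)c1ccc(O)c(OC)c1 | starting material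
2 | 1-[3-methoxy-4-(methoxymethoxy)phenyl]ethan-1-one | CC(=O)c1ccc(OCOC)c(OC)c1 | intermediate
3 | diethyl carbonate | CCOC(=O)OCC | starting material
4 | ethyl 3-[3-methoxy-4-(methoxymethoxy)phenyl]-3-oxopropanoate | CCOC(=O)CC(=O)c1ccc(OCOC)c(OC)c1 | intermediate
5 | ethyl 2-bromo-3-[3-methoxy-4-(methoxymethoxy)phenyl]-3-oxopropanoate (racemic) | CCOC(=O)C(Br)C(=O)c1ccc(OCOC)c(OC)c1 | intermediate
6 | 3,4-dihydroxybenzaldehyde | O=Cc1ccc(O)c(O)c1 | starting material
7 | 3-hydroxy-4-(methoxymethoxy)benzaldehyde | O=Cc1ccc(OCOC)c(O)c1 | intermediate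
8 | tert-butyl (triphenylphosphoranylidene)acetate | CC(C)(C)OC(=O)C=P(c1ccccc1)(c1ccccc1)c1ccccc1 | starting material
9 | tert-butyl (E)-3-[3-hydroxy-4-(methoxymethoxy)phenyl]prop-2-enoate | CC(C)(C)OC(=O)/C=C/c1ccc(OCOC)c(O)c1 | intermediate
10 | ethyl 2-{5-[(E)-3-tert-butoxy-3-oxoprop-1-en-1-yl]-2-(methoxymethoxy)phenoxy}-3-[3-methoxy-4-(methoxymethoxy)phenyl]-3-oxopropanoate (racemic) | CCOC(=O)C(Oc1cc(/C=C/C(=O)OC(C)(C)C)ccc1OCOC)C(=O)c1ccc(OCOC)c(OC)c1 | intermediate
11 | ethyl (2S,3R)-2-{5-[(E)-3-tert-butoxy-3-oxoprop-1-en-1-yl]-2-(methoxymethoxy)phenoxy}-3-hydroxy-3-[3-methoxy-4-(methoxymethoxy)phenyl]propanoate | CCOC(=O)[C@@H](Oc1cc(/C=C/C(=O)OC(C)(C)C)ccc1OCOC)[C@H](O)c1ccc(OCOC)c(OC)c1 | intermediate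
12 | tert-butyl (E)-3-[3-({(1R,2R)-1,3-dihydroxy-1-[3-methoxy-4-(methoxymethoxy)phenyl]propan-2-yl}oxy)-4-(methoxymethoxy)phenyl]prop-2-enoate | OC[C@@H](Oc1cc(/C=C/C(=O)OC(C)(C)C)ccc1OCOC)[C@H](O)c1ccc(OCOC)c(OC)c1 | intermediate
13 | (E)-3-[3-{[(1R,2R)-1,3-dihydroxy-1-(4-hydroxy-3-methoxyphenyl)propan-2-yl]oxy}-4-hydroxyphenyl]prop-2-enoic acid (open-chain trihydroxy acid, formed in the flask) | OC[C@@H](Oc1cc(/C=C/C(=O)O)ccc1O)[C@H](O)c1ccc(O)c(OC)c1 | intermediate
14 | (E)-3-[(2S,3R)-2-(4-hydroxy-3-methoxyphenyl)-3-(hydroxymethyl)-2,3-dihydro-1,4-benzodioxin-6-yl]prop-2-enoic acid (cis ring isomer, formed in the flask) | COc1cc([C@@H]2Oc3ccc(/C=C/C(=O)O)cc3O[C@@H]2CO)ccc1O | intermediate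
15 | (E)-3-[(2R,3R)-2-(4-hydroxy-3-methoxyphenyl)-3-(hydroxymethyl)-2,3-dihydro-1,4-benzodioxin-6-yl]prop-2-enoic acid (trans) | COc1cc([C@H]2Oc3ccc(/C=C/C(=O)O)cc3O[C@@H]2CO)ccc1O | target

**Step count and risks**

Total: 9 steps. Longest linear sequence: 7 steps (steps 1, 2, 3, 6, 7, 8, 9 from acetovanillone); the other branch (steps 4, 5) joins at step 6.

Steps most likely to fail:

Step 7. Stereoconvergence may be incomplete: enolisation at C8 may not outrun the reduction, or the syn/anti discrimination may be poor, leaving C8 of mixed configuration that would show up as lowered enantiopurity of the target. The relative and absolute configuration of 11 should be assigned before it is carried on. If the intrinsic preference proved anti, the antipodal catalyst would give the (2S,3S) ester, which is equally usable because C7 is erased later. Fallback with a different source of C8, an auxiliary-controlled Evans syn-aldol, setting out from 9 and returning at 12: phenol 9 would be O-alkylated with commercial (S)-4-benzyl-3-(chloroacetyl)oxazolidin-2-one (K2CO3, NaI cat., acetone) to give (4S)-4-benzyl-3-{2-[5-((E)-3-tert-butoxy-3-oxoprop-1-en-1-yl)-2-(methoxymethoxy)phenoxy]acetyl}-1,3-oxazolidin-2-one F1. Vanillin would be protected (MOMCl, iPr2NEt, CH2Cl2) as 3-methoxy-4-(methoxymethoxy)benzaldehyde F2. The Z-boron enolate of F1 (Bu2BOTf, iPr2NEt, CH2Cl2, −78 °C) would add to F2 to give the syn adduct (4S)-4-benzyl-3-[(2S,3R)-2-{5-[(E)-3-tert-butoxy-3-oxoprop-1-en-1-yl]-2-(methoxymethoxy)phenoxy}-3-hydroxy-3-[3-methoxy-4-(methoxymethoxy)phenyl]propanoyl]-1,3-oxazolidin-2-one F3, the auxiliary fixing C8. Reductive removal of the auxiliary (NaBH4, THF/H2O, 0 °C to rt) would then give diol 12.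

Step 9. Several things can go wrong in the one-pot acid step. Formaldehyde released from the two acetals may be captured as a cyclic formal on the 1,3-diol or by the electron-rich arenes. The benzylic cation may oligomerise. Equilibration to the trans ring may be slow, and prolonged acid exposure could erode C8 through loss of H8 from the cation. Fallback that separates acetal removal from ring closure, setting out from 12 and returning at 15: the two aryl methoxymethyl ethers would be cleaved without protic acid by TMSOTf/2,2'-bipyridyl (MeCN, 0 °C to rt, then water), which passes through the aryl silyl ethers and sends the methoxymethyl units into the aqueous phase. This would give tert-butyl (E)-3-[3-{[(1R,2R)-1,3-dihydroxy-1-(4-hydroxy-3-methoxyphenyl)propan-2-yl]oxy}-4-hydroxyphenyl]prop-2-enoate F4. A short treatment of F4 with dilute TFA in CH2Cl2, now free of formaldehyde, would close the ring and cleave the tert-butyl ester to give 15.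

Step 6. Bromine transfer from the alpha-bromo 1,3-dicarbonyl to the phenoxide (reductive debromination, ring bromination) or C-alkylation may compete with the SN2 displacement. Fallback that forms the C8–O bond by carbenoid O–H insertion, setting out from 4 and returning at 10: diazo transfer to 4 (4-acetamidobenzenesulfonyl azide, Et3N, MeCN) would give ethyl 2-diazo-3-[3-methoxy-4-(methoxymethoxy)phenyl]-3-oxopropanoate F5. Its Rh2(OAc)4-catalysed decomposition in the presence of phenol 9 (CH2Cl2, reflux) would insert the carbenoid into the phenolic O–H bond to give 10.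

**Further compounds**

F1 | step 7 | (4S)-4-benzyl-3-{2-[5-((E)-3-tert-butoxy-3-oxoprop-1-en-1-yl)-2-(methoxymethoxy)phenoxy]acetyl}-1,3-oxazolidin-2-one | O=C(COc1cc(/C=C/C(=O)OC(C)(C)C)ccc1OCOC)N1[C@@H](Cc2ccccc2)COC1=O
F2 | step 7 | 3-methoxy-4-(methoxymethoxy)benzaldehyde | COCOc1ccc(C=O)cc1OC
F3 | step 7 | (4S)-4-benzyl-3-[(2S,3R)-2-{5-[(E)-3-tert-butoxy-3-oxoprop-1-en-1-yl]-2-(methoxymethoxy)phenoxy}-3-hydroxy-3-[3-methoxy-4-(methoxymethoxy)phenyl]propanoyl]-1,3-oxazolidin-2-one | O=C([C@@H](Oc1cc(/C=C/C(=O)OC(C)(C)C)ccc1OCOC)[C@H](O)c1ccc(OCOC)c(OC)c1)N1[C@@H](Cc2ccccc2)COC1=O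
F4 | step 9 | tert-butyl (E)-3-[3-{[(1R,2R)-1,3-dihydroxy-1-(4-hydroxy-3-methoxyphenyl)propan-2-yl]oxy}-4-hydroxyphenyl]prop-2-enoate | OC[C@@H](Oc1cc(/C=C/C(=O)OC(C)(C)C)ccc1O)[C@H](O)c1ccc(O)c(OC)c1
F5 | step 6 | ethyl 2-diazo-3-[3-methoxy-4-(methoxymethoxy)phenyl]-3-oxopropanoate | CCOC(=O)C(=[N+]=[N-])C(=O)c1ccc(OCOC)c(OC)c1
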